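All runs were generated by integration with constants of no real substance; noise was put on by code.

The ratio to watch is target to all product, and the autumn run, the very flask we are asked about, already shows it.

in all of them: substrate 10 mM; gas 0.54 mM (held)

| charge | other conformer | remark | time |
|---|---|---|---|
| autumn | 0.10 equiv | the very flask that is asked about, followed so far |  |
| flask | 0.100 equiv |  | 2.5 h |

autumn run (percent of the substrate and other conformer together charged)

| time / min | target / % | isomer of the product / % |
|---|---|---|
| 0.667 | 1.5 | 9.5 |
| 2.00 | 3.0 | 27.7 |
| 3.00 | 4.4 | 38.7 |
| 5.00 | 7.6 | 55.7 |
| 8.00 | 10.7 | 71.3 |
| 10.0 | 11.4 | 76.7 |
| 12.0 | 13.1 | 80.9 |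

(each reading ± 0.3 percentage points)

1. amount of target at 2.5 h, in percent of the substrate and other conformer together charged
2. amount of isomer of the product at 2.5 h, in percent of the substrate and other conformer together charged

- the analysis behind the earlier runs scatters by 0.3 percentage points, standard deviation
- at the start none of the gas is in solution
- in a conversion other conformer counts as not yet reacted

We read the autumn columns against each other. Target over target plus isomer, the selectivity, reads 10.2% at 3.00 min and 13.9% at 12.0 min in the autumn run. The two columns together leave 6.00% at that last reading as substrate and other conformer. That fall gives an apparent first-order constant of 0.234 /min, averaged over the run so far.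

Now we count turnovers. The turnover count is the time multiplied by that constant, 35.2 at the asked time, and on this first-order reckoning each turnover divides the unreacted part by e. We assume that both products stand once formed and that the last 6.00% divides at the last selectivity. Our reckoning is then target 13.9% and isomer 86.1%.

The forecast differs: it holds that extra target “tracks the accumulated isomer” and gives target 60% (38% to 72%) and isomer 40% (27% to 62%).

The flask gives target 14.0% and isomer 86.0%.

    reagent + other conformer → isomer of the product (k = 9800 /M/min)
    gas ⇌ reagent, rate k2*(csat - [reagent]) (kL = 5.70 /min)
    substrate ⇌ other conformer (K = 0.190, k = 0.260 /min)
    substrate + reagent → target (k = 95.0 /M/min)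

In these equations target and isomer are both end products. The flask has come to rest by the asked time, with substrate at 0% and other conformer at 0%. At 0.250 h our count leaves 2.99% unreacted, and the flask holds substrate 3.09% and other conformer 0.129%. Ten times the time means 352 turnovers, and the flask still reads target 14.0% and isomer 86.0%, the isomer unchanged.

For a reading at 1.0 h the count is 14.0 turnovers, so we expect the same split as at the asked time. That neighbour gives target 14.0% and isomer 86.0%.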